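**Retrosynthetic overview**
- The target is two copies of one (R)-configured aryl-butenolide joined through a tertiary C–O bond. The last C–O disconnection gives fragment B (free enol OH, prenyl side chain) and fragment A (the same core carrying an (S)-trisubstituted epoxide); the enol OH opens the epoxide at its tertiary carbon.
- The prenyl group of fragment B is disconnected by an aromatic Claisen ([3,3]) rearrangement of a 1,1-dimethylallyl aryl ether, run on an L-tyrosine-derived dioxolanone.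
- The side chain of fragment A comes from nickel-catalysed coupling of an aryl iodide with (R)-2-(oxiran-2-yl)propan-2-ol (from methyl (R)-glycidate), then diol to epoxide with inversion.
- Both quaternary centres come from L-tyrosine: (S)-hydroxy acid, cis pivaldehyde acetal, then enolate aldol anti to tert-butyl.
- Ring order: temporary dioxolanone first, then the butenolide ring of fragment B, then that of fragment A (each by O-acylation and intramolecular aldol condensation); the fragments are joined last and all silyl groups removed together.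

Assumption: tert-butyl 2-methylbut-3-en-2-yl carbonate, 4-(triisopropylsilyloxy)benzaldehyde, acetoxyacetyl chloride and methyl (R)-glycidate are taken as catalogue chemicals.
Abbreviations: TIPS = triisopropylsilyl, TIPSO = triisopropylsilyloxy, prenyl = 3-methylbut-2-enyl.

**Route**

Step 1
Reactants: 1 L-tyrosine
Product: 2 (S)-2-hydroxy-3-(4-hydroxyphenyl)propanoic acid
Conditions: NaNO2, 1 M H2SO4, H2O, 0 °C to rt
Reagents that add atoms: water, O
Why: Diazotisation of the α-amino acid replaces NH2 by OH with net retention (double inversion with carboxylate participation), so the (S) centre of L-tyrosine is kept.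

Step 2
Reactants: 2 (S)-2-hydroxy-3-(4-hydroxyphenyl)propanoic acid; 3 pivaldehyde
Product: 4 (2S,5S)-2-tert-butyl-5-(4-hydroxybenzyl)-1,3-dioxolan-4-one
Conditions: TsOH·H2O (5 mol %), cyclohexane, reflux, Dean–Stark; recrystallisation
Reagents that add atoms: none
Why: Acid-catalysed acetalisation (Seebach self-regeneration of stereocentres) gives the favoured cis-dioxolanone, the new acetal centre (2S) being set by the tyrosine-derived centre and purified by crystallisation.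

Step 3
Reactants: 4 (2S,5S)-2-tert-butyl-5-(4-hydroxybenzyl)-1,3-dioxolan-4-one; 5 tert-butyl 2-methylbut-3-en-2-yl carbonate
Product: 6 (2S,5S)-2-tert-butyl-5-[4-(2-methylbut-3-en-2-yloxy)benzyl]-1,3-dioxolan-4-one
Conditions: Pd(PPh3)4 (5 mol %), 4 Å MS, THF, 0 °C to rt
Reagents that add atoms: none
Why: Tsuji–Trost O-allylation: zerovalent palladium ionises the carbonate to a 1,1-dimethyl-π-allyl complex that the phenoxide attacks at the more substituted terminus under kinetic control, giving the tertiary aryl ether.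

Step 4
Reactants: 6 (2S,5S)-2-tert-butyl-5-[4-(2-methylbut-3-en-2-yloxy)benzyl]-1,3-dioxolan-4-one
Product: 7 (2S,5S)-2-tert-butyl-5-(4-hydroxy-3-prenylbenzyl)-1,3-dioxolan-4-one
Conditions: toluene, 115 °C (sealed tube)
Reagents that add atoms: none
Why: Aromatic Claisen rearrangement: the [3,3]-sigmatropic shift and rearomatisation form the aryl–CH2 bond at the free ortho position (para is blocked) with allylic transposition to the prenyl group, under neutral conditions that leave both stereocentres alone.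

Step 5
Reactants: 7 (2S,5S)-2-tert-butyl-5-(4-hydroxy-3-prenylbenzyl)-1,3-dioxolan-4-one
Product: 8 (2S,5S)-2-tert-butyl-5-(3-prenyl-4-TIPSO-benzyl)-1,3-dioxolan-4-one
Conditions: TIPSCl, imidazole, DMF, 40 °C
Reagents that add atoms: triisopropylsilyl chloride, CC(C)[Si](Cl)(C(C)C)C(C)C
Why: Standard phenol silylation; the bulky aryl silyl ether survives the enolate, carbonate/methanol and DBU steps that follow.

Step 6
Reactants: 8 (2S,5S)-2-tert-butyl-5-(3-prenyl-4-TIPSO-benzyl)-1,3-dioxolan-4-one; 9 4-(triisopropylsilyloxy)benzaldehyde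
Product: 11 methyl (2R)-2,3-dihydroxy-2-(3-prenyl-4-TIPSO-benzyl)-3-(4-TIPSO-phenyl)propanoate (both C3 epimers), via aldol adduct 10 (not isolated)
Conditions: LiN(i-Pr)2, THF, −78 °C; 9, −78 °C; then MeOH, K2CO3 (0.3 equiv), −78 to 0 °C; aq. NH4Cl
Reagents that add atoms: methanol, CO
Why: The planar dioxolanone enolate keeps only the acetal stereocentre, so the aldol addition occurs on the face anti to tert-butyl and sets the quaternary centre as (R); base methanolysis then opens the acylal to the methyl ester with loss of pivaldehyde.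

Step 7
Reactants: 11 methyl (2R)-2,3-dihydroxy-2-(3-prenyl-4-TIPSO-benzyl)-3-(4-TIPSO-phenyl)propanoate
Product: 12 methyl (2R)-2-hydroxy-3-oxo-2-(3-prenyl-4-TIPSO-benzyl)-3-(4-TIPSO-phenyl)propanoate
Conditions: Dess–Martin periodinane, pyridine, CH2Cl2, 0 °C to rt
Reagents that add atoms: none
Why: Dess–Martin oxidation converts the secondary benzylic alcohol to the aryl ketone while the tertiary alcohol cannot react, so both carbinol epimers converge.

Step 8
Reactants: 12 methyl (2R)-2-hydroxy-3-oxo-2-(3-prenyl-4-TIPSO-benzyl)-3-(4-TIPSO-phenyl)propanoate; 13 acetoxyacetyl chloride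
Product: 14 methyl (2R)-2-(acetoxyacetoxy)-3-oxo-2-(3-prenyl-4-TIPSO-benzyl)-3-(4-TIPSO-phenyl)propanoate
Conditions: pyridine, DMAP (20 mol %), CH2Cl2, 0 °C to rt
Reagents that add atoms: none
Why: DMAP-catalysed O-acylation of the tertiary α-hydroxy group installs the glycolate unit that becomes C4 and C5 of the butenolide.

Step 9
Reactants: 14 methyl (2R)-2-(acetoxyacetoxy)-3-oxo-2-(3-prenyl-4-TIPSO-benzyl)-3-(4-TIPSO-phenyl)propanoate
Product: 15 methyl (2R)-4-hydroxy-5-oxo-2-(3-prenyl-4-TIPSO-benzyl)-3-(4-TIPSO-phenyl)-2,5-dihydrofuran-2-carboxylate (fragment B)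
Conditions: DBU (2.5 equiv), MeCN, 0 °C to rt; aq. citric acid
Reagents that add atoms: none
Why: Intramolecular aldol (Knoevenagel-type) condensation: the acetoxyacetate enolate closes 5-exo onto the aryl ketone, and acetyl transfer, elimination and loss of acetate give the 3-hydroxy-4-aryl butenolide without touching the quaternary centre.

Step 10
Reactants: 16 methyl (R)-oxirane-2-carboxylate
Product: 17 (R)-2-(oxiran-2-yl)propan-2-ol
Conditions: MeMgCl (2.2 equiv), THF, −78 to −20 °C; aq. NH4Cl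
Reagents that add atoms: methylmagnesium chloride, C[Mg]Cl
Why: Double Grignard addition to the ester is faster than epoxide opening at low temperature and converts CO2Me into CMe2OH without touching the purchased stereocentre.

Step 11
Reactants: 4 (2S,5S)-2-tert-butyl-5-(4-hydroxybenzyl)-1,3-dioxolan-4-one
Product: 18 (2S,5S)-2-tert-butyl-5-(4-hydroxy-3-iodobenzyl)-1,3-dioxolan-4-one
Conditions: N-iodosuccinimide (1.05 equiv), TsOH·H2O (5 mol %), MeCN, 0 °C, 1 h
Reagents that add atoms: N-iodosuccinimide, O=C1CCC(=O)N1I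
Why: Electrophilic aromatic iodination goes ortho to the phenol OH (para is blocked) and stops at mono-substitution with one equivalent of reagent.

Step 12
Reactants: 18 (2S,5S)-2-tert-butyl-5-(4-hydroxy-3-iodobenzyl)-1,3-dioxolan-4-one
Product: 19 (2S,5S)-2-tert-butyl-5-(3-iodo-4-TIPSO-benzyl)-1,3-dioxolan-4-one
Conditions: TIPSCl, imidazole, DMF, 40 °C
Reagents that add atoms: triisopropylsilyl chloride, CC(C)[Si](Cl)(C(C)C)C(C)C
Why: Phenol silylation; the protected oxygen cannot later cyclise onto the neighbouring epoxide.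

Step 13
Reactants: 19 (2S,5S)-2-tert-butyl-5-(3-iodo-4-TIPSO-benzyl)-1,3-dioxolan-4-one; 17 (R)-2-(oxiran-2-yl)propan-2-ol
Product: 20 (2S,5S)-2-tert-butyl-5-{3-[(2R)-2,3-dihydroxy-3-methylbutyl]-4-TIPSO-benzyl}-1,3-dioxolan-4-one
Conditions: NiCl2(dme) (10 mol %), 2,2′-bipyridine (10 mol %), NaI (0.5 equiv), Et3N·HCl, Mn powder, DMPU, 25 °C
Reagents that add atoms: none
Why: Nickel-catalysed reductive cross-electrophile coupling: iodide opens the epoxide at its CH2 terminus and the resulting primary radical is captured by the arylnickel species from 19, so the C–O stereocentre is untouched and the ester-like dioxolanone is tolerated.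

Step 14
Reactants: 20 (2S,5S)-2-tert-butyl-5-{3-[(2R)-2,3-dihydroxy-3-methylbutyl]-4-TIPSO-benzyl}-1,3-dioxolan-4-one
Product: 22 (2S,5S)-2-tert-butyl-5-{3-[((2S)-3,3-dimethyloxiran-2-yl)methyl]-4-TIPSO-benzyl}-1,3-dioxolan-4-one, via mesylate 21 (not isolated)
Conditions: MsCl (1.1 equiv), Et3N, CH2Cl2, −20 °C; then NaH, THF, 0 °C
Reagents that add atoms: none
Why: Selective mesylation of the secondary OH and intramolecular Williamson (SN2) closure by the tertiary alkoxide invert the carbinol carbon, turning the (R)-diol into the (S)-epoxide.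

Step 15
Reactants: 22 (2S,5S)-2-tert-butyl-5-{3-[((2S)-3,3-dimethyloxiran-2-yl)methyl]-4-TIPSO-benzyl}-1,3-dioxolan-4-one; 9 4-(triisopropylsilyloxy)benzaldehyde
Product: 24 methyl (2R)-2-{3-[((2S)-3,3-dimethyloxiran-2-yl)methyl]-4-TIPSO-benzyl}-2,3-dihydroxy-3-(4-TIPSO-phenyl)propanoate (both C3 epimers), via aldol adduct 23 (not isolated)
Conditions: LiN(i-Pr)2, THF, −78 °C; 9, −78 °C; then MeOH, K2CO3 (0.3 equiv), −78 to 0 °C; aq. NH4Cl
Reagents that add atoms: methanol, CO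
Why: As in step 6, the aldol addition of the dioxolanone enolate anti to tert-butyl sets the quaternary centre as (R) before methanolysis releases pivaldehyde; the epoxide is inert to the cold amide base and to carbonate.

Step 16
Reactants: 24 methyl (2R)-2-{3-[((2S)-3,3-dimethyloxiran-2-yl)methyl]-4-TIPSO-benzyl}-2,3-dihydroxy-3-(4-TIPSO-phenyl)propanoate
Product: 25 methyl (2R)-2-{3-[((2S)-3,3-dimethyloxiran-2-yl)methyl]-4-TIPSO-benzyl}-2-hydroxy-3-oxo-3-(4-TIPSO-phenyl)propanoate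
Conditions: Dess–Martin periodinane, pyridine, CH2Cl2, 0 °C to rt
Reagents that add atoms: none
Why: Buffered Dess–Martin oxidation of the secondary benzylic alcohol to the ketone leaves the tertiary alcohol and the epoxide untouched.

Step 17
Reactants: 25 methyl (2R)-2-{3-[((2S)-3,3-dimethyloxiran-2-yl)methyl]-4-TIPSO-benzyl}-2-hydroxy-3-oxo-3-(4-TIPSO-phenyl)propanoate; 13 acetoxyacetyl chloride
Product: 26 methyl (2R)-2-(acetoxyacetoxy)-2-{3-[((2S)-3,3-dimethyloxiran-2-yl)methyl]-4-TIPSO-benzyl}-3-oxo-3-(4-TIPSO-phenyl)propanoate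
Conditions: pyridine, DMAP (20 mol %), CH2Cl2, 0 °C to rt
Reagents that add atoms: none
Why: DMAP-catalysed acylation of the tertiary alcohol, as in step 8, in excess pyridine so that no free acid reaches the epoxide.

Step 18
Reactants: 26 methyl (2R)-2-(acetoxyacetoxy)-2-{3-[((2S)-3,3-dimethyloxiran-2-yl)methyl]-4-TIPSO-benzyl}-3-oxo-3-(4-TIPSO-phenyl)propanoate
Product: 28 methyl (2R)-2-{3-[((2S)-3,3-dimethyloxiran-2-yl)methyl]-4-TIPSO-benzyl}-5-oxo-4-TIPSO-3-(4-TIPSO-phenyl)-2,5-dihydrofuran-2-carboxylate (fragment A), via enol 27 (not isolated)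
Conditions: DBU (2.5 equiv), MeCN, 0 °C to rt; then TIPSCl (3 equiv), 0 °C to rt; pH 7 work-up
Reagents that add atoms: triisopropylsilyl chloride, CC(C)[Si](Cl)(C(C)C)C(C)C
Why: The same DBU-mediated intramolecular aldol condensation as in step 9 builds the butenolide, and the enolate is O-silylated in the flask so the acidic enol never sits free beside the epoxide.

Step 19
Reactants: 28 fragment A; 15 fragment B
Product: 29 penta-TIPS ether of the target (four aryl oxygens and the enol oxygen of the fragment A half silylated)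
Conditions: BF3·OEt2 (20 mol %), 4 Å MS, CH2Cl2, −78 to −30 °C (15 in 1.5-fold excess)
Reagents that add atoms: none
Why: Lewis-acid-promoted epoxide opening with SN1-like regiochemistry: the only free hydroxyl, the acidic enol OH of 15, attacks the tertiary carbon of the activated epoxide, forming the tertiary enol ether and leaving the (S) carbinol carbon untouched.

Step 20
Reactants: 29 penta-TIPS ether of the target
Product: 30 asperbutenolide A
Conditions: Bu4NF (6 equiv), AcOH (6 equiv), THF, 0 °C to rt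
Reagents that add atoms: none
Why: Fluoride-mediated global desilylation cleaves the four aryl and one enol silyl ethers, and the acetic acid buffer keeps the lactones, the prenyl group and the tertiary enol ether intact.

**Compound list**
1 | L-tyrosine | N[C@@H](Cc1ccc(O)cc1)C(=O)O | starting material
2 | (S)-2-hydroxy-3-(4-hydroxyphenyl)propanoic acid | O[C@@H](Cc1ccc(O)cc1)C(=O)O | intermediate
3 | pivaldehyde | CC(C)(C)C=O | starting material
4 | (2S,5S)-2-tert-butyl-5-(4-hydroxybenzyl)-1,3-dioxolan-4-one (cis) | CC(C)(C)[C@H]1O[C@@H](Cc2ccc(O)cc2)C(=O)O1 | intermediate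
5 | tert-butyl 2-methylbut-3-en-2-yl carbonate | C=CC(C)(C)OC(=O)OC(C)(C)C | starting material
6 | (2S,5S)-2-tert-butyl-5-[4-(2-methylbut-3-en-2-yloxy)benzyl]-1,3-dioxolan-4-one | CC(C)(C)[C@H]1O[C@@H](Cc2ccc(OC(C)(C)C=C)cc2)C(=O)O1 | intermediate
7 | (2S,5S)-2-tert-butyl-5-(4-hydroxy-3-prenylbenzyl)-1,3-dioxolan-4-one | CC(C)(C)[C@H]1O[C@@H](Cc2ccc(O)c(CC=C(C)C)c2)C(=O)O1 | intermediate
8 | (2S,5S)-2-tert-butyl-5-(3-prenyl-4-TIPSO-benzyl)-1,3-dioxolan-4-one | CC(C)(C)[C@H]1O[C@@H](Cc2ccc(O[Si](C(C)C)(C(C)C)C(C)C)c(CC=C(C)C)c2)C(=O)O1 | intermediate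
9 | 4-(triisopropylsilyloxy)benzaldehyde | O=Cc1ccc(O[Si](C(C)C)(C(C)C)C(C)C)cc1 | starting material
10 | (2S,5R)-2-tert-butyl-5-[hydroxy(4-TIPSO-phenyl)methyl]-5-(3-prenyl-4-TIPSO-benzyl)-1,3-dioxolan-4-one (both carbinol epimers) | CC(C)(C)[C@H]1O[C@@](C(O)c2ccc(O[Si](C(C)C)(C(C)C)C(C)C)cc2)(Cc2ccc(O[Si](C(C)C)(C(C)C)C(C)C)c(CC=C(C)C)c2)C(=O)O1 | intermediate (not isolated)
11 | methyl (2R)-2,3-dihydroxy-2-(3-prenyl-4-TIPSO-benzyl)-3-(4-TIPSO-phenyl)propanoate (both C3 epimers) | COC(=O)[C@@](O)(Cc1ccc(O[Si](C(C)C)(C(C)C)C(C)C)c(CC=C(C)C)c1)C(O)c1ccc(O[Si](C(C)C)(C(C)C)C(C)C)cc1 | intermediate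
12 | methyl (2R)-2-hydroxy-3-oxo-2-(3-prenyl-4-TIPSO-benzyl)-3-(4-TIPSO-phenyl)propanoate | COC(=O)[C@@](O)(Cc1ccc(O[Si](C(C)C)(C(C)C)C(C)C)c(CC=C(C)C)c1)C(=O)c1ccc(O[Si](C(C)C)(C(C)C)C(C)C)cc1 | intermediate
13 | acetoxyacetyl chloride | CC(=O)OCC(=O)Cl | starting material
14 | methyl (2R)-2-(acetoxyacetoxy)-3-oxo-2-(3-prenyl-4-TIPSO-benzyl)-3-(4-TIPSO-phenyl)propanoate | COC(=O)[C@@](OC(=O)COC(C)=O)(Cc1ccc(O[Si](C(C)C)(C(C)C)C(C)C)c(CC=C(C)C)c1)C(=O)c1ccc(O[Si](C(C)C)(C(C)C)C(C)C)cc1 | intermediate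
15 | methyl (2R)-4-hydroxy-5-oxo-2-(3-prenyl-4-TIPSO-benzyl)-3-(4-TIPSO-phenyl)-2,5-dihydrofuran-2-carboxylate (fragment B) | COC(=O)[C@]1(Cc2ccc(O[Si](C(C)C)(C(C)C)C(C)C)c(CC=C(C)C)c2)OC(=O)C(O)=C1c1ccc(O[Si](C(C)C)(C(C)C)C(C)C)cc1 | intermediate
16 | methyl (R)-oxirane-2-carboxylate (methyl (R)-glycidate) | COC(=O)[C@H]1CO1 | starting material
17 | (R)-2-(oxiran-2-yl)propan-2-ol | CC(C)(O)[C@H]1CO1 | intermediate
18 | (2S,5S)-2-tert-butyl-5-(4-hydroxy-3-iodobenzyl)-1,3-dioxolan-4-one | CC(C)(C)[C@H]1O[C@@H](Cc2ccc(O)c(I)c2)C(=O)O1 | intermediate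
19 | (2S,5S)-2-tert-butyl-5-(3-iodo-4-TIPSO-benzyl)-1,3-dioxolan-4-one | CC(C)(C)[C@H]1O[C@@H](Cc2ccc(O[Si](C(C)C)(C(C)C)C(C)C)c(I)c2)C(=O)O1 | intermediate
20 | (2S,5S)-2-tert-butyl-5-{3-[(2R)-2,3-dihydroxy-3-methylbutyl]-4-TIPSO-benzyl}-1,3-dioxolan-4-one | CC(C)(C)[C@H]1O[C@@H](Cc2ccc(O[Si](C(C)C)(C(C)C)C(C)C)c(C[C@@H](O)C(C)(C)O)c2)C(=O)O1 | intermediate
21 | (2S,5S)-2-tert-butyl-5-{3-[(2R)-3-hydroxy-2-(methanesulfonyloxy)-3-methylbutyl]-4-TIPSO-benzyl}-1,3-dioxolan-4-one | CC(C)(C)[C@H]1O[C@@H](Cc2ccc(O[Si](C(C)C)(C(C)C)C(C)C)c(C[C@@H](OS(C)(=O)=O)C(C)(C)O)c2)C(=O)O1 | intermediate (not isolated)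
22 | (2S,5S)-2-tert-butyl-5-{3-[((2S)-3,3-dimethyloxiran-2-yl)methyl]-4-TIPSO-benzyl}-1,3-dioxolan-4-one | CC(C)(C)[C@H]1O[C@@H](Cc2ccc(O[Si](C(C)C)(C(C)C)C(C)C)c(C[C@@H]3OC3(C)C)c2)C(=O)O1 | intermediate
23 | (2S,5R)-2-tert-butyl-5-{3-[((2S)-3,3-dimethyloxiran-2-yl)methyl]-4-TIPSO-benzyl}-5-[hydroxy(4-TIPSO-phenyl)methyl]-1,3-dioxolan-4-one (both carbinol epimers) | CC(C)(C)[C@H]1O[C@@](C(O)c2ccc(O[Si](C(C)C)(C(C)C)C(C)C)cc2)(Cc2ccc(O[Si](C(C)C)(C(C)C)C(C)C)c(C[C@@H]3OC3(C)C)c2)C(=O)O1 | intermediate (not isolated)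
24 | methyl (2R)-2-{3-[((2S)-3,3-dimethyloxiran-2-yl)methyl]-4-TIPSO-benzyl}-2,3-dihydroxy-3-(4-TIPSO-phenyl)propanoate (both C3 epimers) | COC(=O)[C@@](O)(Cc1ccc(O[Si](C(C)C)(C(C)C)C(C)C)c(C[C@@H]2OC2(C)C)c1)C(O)c1ccc(O[Si](C(C)C)(C(C)C)C(C)C)cc1 | intermediate
25 | methyl (2R)-2-{3-[((2S)-3,3-dimethyloxiran-2-yl)methyl]-4-TIPSO-benzyl}-2-hydroxy-3-oxo-3-(4-TIPSO-phenyl)propanoate | COC(=O)[C@@](O)(Cc1ccc(O[Si](C(C)C)(C(C)C)C(C)C)c(C[C@@H]2OC2(C)C)c1)C(=O)c1ccc(O[Si](C(C)C)(C(C)C)C(C)C)cc1 | intermediate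
26 | methyl (2R)-2-(acetoxyacetoxy)-2-{3-[((2S)-3,3-dimethyloxiran-2-yl)methyl]-4-TIPSO-benzyl}-3-oxo-3-(4-TIPSO-phenyl)propanoate | COC(=O)[C@@](OC(=O)COC(C)=O)(Cc1ccc(O[Si](C(C)C)(C(C)C)C(C)C)c(C[C@@H]2OC2(C)C)c1)C(=O)c1ccc(O[Si](C(C)C)(C(C)C)C(C)C)cc1 | intermediate
27 | methyl (2R)-2-{3-[((2S)-3,3-dimethyloxiran-2-yl)methyl]-4-TIPSO-benzyl}-4-hydroxy-5-oxo-3-(4-TIPSO-phenyl)-2,5-dihydrofuran-2-carboxylate (present as its DBU salt) | COC(=O)[C@]1(Cc2ccc(O[Si](C(C)C)(C(C)C)C(C)C)c(C[C@@H]3OC3(C)C)c2)OC(=O)C(O)=C1c1ccc(O[Si](C(C)C)(C(C)C)C(C)C)cc1 | intermediate (not isolated)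
28 | methyl (2R)-2-{3-[((2S)-3,3-dimethyloxiran-2-yl)methyl]-4-TIPSO-benzyl}-5-oxo-4-TIPSO-3-(4-TIPSO-phenyl)-2,5-dihydrofuran-2-carboxylate (fragment A) | COC(=O)[C@]1(Cc2ccc(O[Si](C(C)C)(C(C)C)C(C)C)c(C[C@@H]3OC3(C)C)c2)OC(=O)C(O[Si](C(C)C)(C(C)C)C(C)C)=C1c1ccc(O[Si](C(C)C)(C(C)C)C(C)C)cc1 | intermediate
29 | penta-TIPS ether of asperbutenolide A (four aryl oxygens and the free enol oxygen silylated; secondary OH free) | COC(=O)[C@]1(Cc2ccc(O[Si](C(C)C)(C(C)C)C(C)C)c(C[C@H](O)C(C)(C)OC3=C(c4ccc(O[Si](C(C)C)(C(C)C)C(C)C)cc4)[C@](Cc4ccc(O[Si](C(C)C)(C(C)C)C(C)C)c(CC=C(C)C)c4)(C(=O)OC)OC3=O)c2)OC(=O)C(O[Si](C(C)C)(C(C)C)C(C)C)=C1c1ccc(O[Si](C(C)C)(C(C)C)C(C)C)cc1 | intermediate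
30 | asperbutenolide A | COC(=O)[C@]1(Cc2ccc(O)c(C[C@H](O)C(C)(C)OC3=C(c4ccc(O)cc4)[C@](Cc4ccc(O)c(CC=C(C)C)c4)(C(=O)OC)OC3=O)c2)OC(=O)C(O)=C1c1ccc(O)cc1 | target

**Step count and risks**
Total step count: 20. Longest linear sequence: 12 steps (1, 2, 11 to 18, 19, 20).

The three steps most likely to fail:

First, step 19, the fragment coupling. The activated epoxide can rearrange by hydride shift to a ketone, the neighbouring aryl silyl ether oxygen can attack it, and the enol is a weak nucleophile. The fallback replaces epoxide opening by an SN1 etherification with a tertiary trichloroacetimidate; it sets out from 28 and comes back at 30. Aqueous HClO4 (cat.) in THF hydrolyses the epoxide at the tertiary carbon, and the labile enol silyl ether with it, to the (S)-diol enol F1. TIPSCl/DBU and then Et3SiCl/imidazole give the enol-TIPS, secondary-triethylsilyl ether with free tertiary alcohol F2. Cl3CCN with catalytic DBU gives the tertiary trichloroacetimidate F3. This alkylates the enol OH of 15 (cyclohexane–CH2Cl2, 5 mol % BF3·OEt2) to the fully silylated dimer F4, which is desilylated under the conditions of step 20 to 30.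

Second, step 13, the nickel-catalysed coupling. The aryl iodide is electron-rich and flanked by a bulky silyloxy group, so reduction to the arene or biaryl formation may win. The fallback uses a polar aryl-metal epoxide opening; it sets out from 19 and comes back at 20. Iodine–magnesium exchange with i-PrMgCl·LiCl (THF, −40 °C) gives the arylmagnesium chloride F5. The chloromagnesium alkoxide F6 (from 17 and i-PrMgCl) is added with CuI (10 mol %) and the mixture is warmed to −10 °C, so that the aryl group opens the epoxide at CH2. NH4Cl work-up gives 20.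

Third, step 9, the butenolide ring closure (the same reaction recurs in step 18). The glycolate enolate may attack the methyl ester instead of the ketone (Dieckmann closure to a tetronic acid), or the α-acyloxy-β-keto ester may fragment. The fallback builds the ring by intramolecular Wittig reaction and oxidises C4 afterwards; it sets out from 12 and comes back at 15. Ph3P=C=C=O in toluene at 110 °C acylates the tertiary alcohol and closes the ring to the C4-unsubstituted butenolide F7. Nucleophilic epoxidation (t-BuOOH, DBU, CH2Cl2, 0 °C) gives the epoxy lactone F8. InCl3 (20 mol %, THF, rt) opens it at the benzylic carbon, and a 1,2-hydride shift (Meinwald rearrangement) with enolisation gives 15.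

**Further compounds**
F1 | step 19 | methyl (2R)-2-{3-[(2S)-2,3-dihydroxy-3-methylbutyl]-4-TIPSO-benzyl}-4-hydroxy-5-oxo-3-(4-TIPSO-phenyl)-2,5-dihydrofuran-2-carboxylate | COC(=O)[C@]1(Cc2ccc(O[Si](C(C)C)(C(C)C)C(C)C)c(C[C@H](O)C(C)(C)O)c2)OC(=O)C(O)=C1c1ccc(O[Si](C(C)C)(C(C)C)C(C)C)cc1
F2 | step 19 | methyl (2R)-2-{3-[(2S)-3-hydroxy-3-methyl-2-(triethylsilyloxy)butyl]-4-TIPSO-benzyl}-5-oxo-4-TIPSO-3-(4-TIPSO-phenyl)-2,5-dihydrofuran-2-carboxylate | COC(=O)[C@]1(Cc2ccc(O[Si](C(C)C)(C(C)C)C(C)C)c(C[C@H](O[Si](CC)(CC)CC)C(C)(C)O)c2)OC(=O)C(O[Si](C(C)C)(C(C)C)C(C)C)=C1c1ccc(O[Si](C(C)C)(C(C)C)C(C)C)cc1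
F3 | step 19 | tertiary 2,2,2-trichloroacetimidate of F2 | COC(=O)[C@]1(Cc2ccc(O[Si](C(C)C)(C(C)C)C(C)C)c(C[C@H](O[Si](CC)(CC)CC)C(C)(C)OC(=N)C(Cl)(Cl)Cl)c2)OC(=O)C(O[Si](C(C)C)(C(C)C)C(C)C)=C1c1ccc(O[Si](C(C)C)(C(C)C)C(C)C)cc1
F4 | step 19 | penta-TIPS ether of asperbutenolide A carrying a triethylsilyl ether on the secondary carbinol | COC(=O)[C@]1(Cc2ccc(O[Si](C(C)C)(C(C)C)C(C)C)c(C[C@H](O[Si](CC)(CC)CC)C(C)(C)OC3=C(c4ccc(O[Si](C(C)C)(C(C)C)C(C)C)cc4)[C@](Cc4ccc(O[Si](C(C)C)(C(C)C)C(C)C)c(CC=C(C)C)c4)(C(=O)OC)OC3=O)c2)OC(=O)C(O[Si](C(C)C)(C(C)C)C(C)C)=C1c1ccc(O[Si](C(C)C)(C(C)C)C(C)C)cc1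
F5 | step 13 | {5-[((2S,4S)-2-tert-butyl-5-oxo-1,3-dioxolan-4-yl)methyl]-2-TIPSO-phenyl}magnesium chloride | CC(C)(C)[C@H]1O[C@@H](Cc2ccc(O[Si](C(C)C)(C(C)C)C(C)C)c([Mg]Cl)c2)C(=O)O1
F6 | step 13 | chloromagnesium (R)-2-(oxiran-2-yl)propan-2-olate | CC(C)(O[Mg]Cl)[C@H]1CO1
F7 | step 9 | methyl (2R)-5-oxo-2-(3-prenyl-4-TIPSO-benzyl)-3-(4-TIPSO-phenyl)-2,5-dihydrofuran-2-carboxylate | COC(=O)[C@]1(Cc2ccc(O[Si](C(C)C)(C(C)C)C(C)C)c(CC=C(C)C)c2)OC(=O)C=C1c1ccc(O[Si](C(C)C)(C(C)C)C(C)C)cc1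
F8 | step 9 | methyl (4R)-2-oxo-4-(3-prenyl-4-TIPSO-benzyl)-5-(4-TIPSO-phenyl)-3,6-dioxabicyclo[3.1.0]hexane-4-carboxylate (epoxide diastereomers) | COC(=O)[C@]1(Cc2ccc(O[Si](C(C)C)(C(C)C)C(C)C)c(CC=C(C)C)c2)OC(=O)C2OC21c1ccc(O[Si](C(C)C)(C(C)C)C(C)C)cc1
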